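The trap in this flask is to book every point lost by the starting material as target: in the noon run at 20.0 s the starting material is down by 49.2 % of its charge, yet target reads 44.6 %, less than that loss. The runs and the questions are these.

| flask | starting material | partner | second substrate | protic impurity | remark | time |
|---|---|---|---|---|---|---|
| noon | 0.19 M | 0.80 equiv | 0.50 equiv | 11 mM | run made earlier |  |
| winter | 0.19 M | 0.80 equiv | 0.50 equiv | 33 mM | run made earlier |  |
| amber | 0.19 M | 0.800 equiv | 0.500 equiv | 9.50 mM |  | 2.0 min |
| grey | 0.19 M | 0.800 equiv | 0.500 equiv | 24.0 mM |  | 2.0 min |

- noon (time / s: starting material / %, target / %): 10.0: 51.3, 41.5; 12.0: 50.6, 42.8; 20.0: 50.8, 44.6; 30.0: 51.1, 42.9; 50.0: 53.4, 41.1; 60.0: 53.7, 40.2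
- winter (time / s: starting material / %, target / %): 10.0: 42.9, 38.7; 12.0: 42.6, 39.5; 20.0: 42.7, 39.8; 40.0: 44.5, 38.5; 60.0: 46.3, 36.2

(readings scatter by 0.5 percentage points)

- what was read earlier has a scatter of 0.5 percentage points, one standard deviation
- candidate steps: second substrate + partner -> second product; starting material + partner <-> target; starting material + protic impurity -> quenched substrate

- which of these there is most of at the end, counted by the starting material in it, amber (starting material / target)
- which of these there is most of at the end, counted by the starting material in it, grey (starting material / target)
- how much there is at the end of the one of these that leads, in percent of the starting material charged: amber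
- how much there is at the end of the one of these that leads, in percent of the starting material charged: grey

My bench rule is that a protic impurity takes its own amount of starting material, one for one, as the limiting reagent of that quench (9.50 mM against 0.19 M in amber). So I carry the pool: the percentage of the charge still able to stand as free starting material or as target once that toll is paid, the charge less c(protic impurity)/c(starting material), 95.0 % for amber and 87.4 % for grey. The rule passes on the earlier runs: the noon pool is 94.2 % and its last two peaks sum to 93.9 %, while the winter pool is 82.6 % against a sum of 82.5 %.

The rule stops at the split inside the pool. My zero of the scale is the even line, half of the pool, which in amber means 47.5 % bound to partner. The partner charge of 0.800 equiv clears that, a ratio of 1.68 to the line, but the second substrate's 0.500 equiv draws on the same partner, so this ratio gives no verdict on the split. The readings already sit on the starting-material side: the lowest noon reading is 50.6 %, above its line, and the lowest winter reading is 42.6 %, above its line too. Noon starting material climbs from 50.8 % to 53.7 % by 60.0 s, so I take the last shares of the pool, 57.0 % in noon and 56.0 % in winter, as my estimated floors: I expect starting material to lead, with floors of 54.2 % in amber and 48.9 % in grey.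

The forecast goes further than my floors. It also has starting material leading, with 58.8 % (56.8 % to 60.8 %) in amber and 53.4 % (51.4 % to 55.4 %) in grey, on the ground that “the second substrate slowly and irreversibly drains partner”.

    second substrate + partner → second product (k = 0.0990 M⁻¹ s⁻¹)
    starting material + partner ⇌ target (K = 15.0 M⁻¹, k = 1.20 M⁻¹ s⁻¹)
    starting material + protic impurity → quenched substrate (k = 5.10 M⁻¹ s⁻¹)

Starting material leads at 58.9 % in amber and 53.1 % in grey, both inside the forecast's ranges. In amber the protic impurity stands at 0 % of its charge with quenched substrate at 5.00 %, and starting material plus target come to 95.0 % against the pool of 95.0 %. A neighbouring flask, like amber but charged with 0.038 M of protic impurity, has a pool of 80.0 % and an even line at 40.0 %. It ends with starting material at 47.7 % and target at 32.3 %, which sum to 80.0 %, with starting material above the line.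

The runs were generated by integration from invented constants.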